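(The runs come from a simulation for substances that don't exist, and the scatter is random.)

In a closed flask the substrate charged stays counted whatever it becomes, so you can read each percentage of target as a fraction kept and ask what multiplies it down when the loading changes.

the same everywhere: free catalyst 0.50 µM
- autumn: substrate 0.50 mM; run made earlier
- winter: substrate 2 mM; run made earlier
- flask: substrate 1.0 mM; time 12 min

| run | time / min | target / % |
|---|---|---|
| autumn | 0.167 | 31.4 |
| autumn | 0.333 | 41.2 |
| autumn | 0.667 | 35.9 |
| autumn | 1.33 | 14.0 |
| autumn | 3.00 | 0.3 |
| autumn | 6.00 | 0.5 |
| autumn | 15.0 | 0 |
| winter | 0.167 | 22.3 |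
| winter | 0.333 | 31.5 |
| winter | 0.667 | 30.9 |
| winter | 1.33 | 11.1 |
| winter | 3.00 | 0.8 |
| winter | 6.00 | 0 |
| winter | 15.0 | 0 |

(readings scatter by 0.3 percentage points)

- what was read earlier has a scatter of 0.3 percentage points, one standard deviation

1. when, up to 12 min, the flask holds most target
2. the amount of target, in percent of the substrate charged, at that time

The winter run looks like the autumn run with a larger c(substrate): both have their highest reading at 0.333 min and both end with target at 0%, so the clock has hardly moved. Yet winter reads 31.5% there against 41.2%. A chain of steps each first order in what it consumes, with the catalyst held, gives equal percentages at any charge, so a step that grows with the substrate charged seems to take target away in winter. I therefore work with the keep exponent, the logarithm of the ratio of fractions kept per mM of extra substrate charged at equal catalyst, 0.179 mM⁻¹ as read from these two readings. The flask, with 0.500 mM more than autumn, keeps 0.914 of autumn, so my reckoning is 37.7% at that reading time, with its peak possibly a little higher.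

The forecast, reckoned differently from mine, says 37.5% at 0.45 min, on the ground that “The flask at 1 mM lies midway between the runs on a log scale”.

The flask gives 39.3% at 0.422 min.

    catalyst intermediate → free catalyst + target (k = 295 s⁻¹)
    free catalyst + target → free catalyst + over-reaction product (k = 68000 L mol⁻¹ s⁻¹)
    substrate + free catalyst → catalyst intermediate (k = 1.10 × 10⁵ L mol⁻¹ s⁻¹)
    substrate + target → side product (k = 17.3 L mol⁻¹ s⁻¹)

At 0.240 min in this flask, target goes 3.2 times faster by the pseudo-first-order step on free catalyst than by the step with substrate. Of these two losses of target, the second, with a half-life for target of 1.3 min at that moment, is the one whose rate carries c(substrate). The exponent takes the autumn peak of 42.6% down to 38.9% for this flask. In the neighbour with 2.00 µM of free catalyst, I shorten the clock 4.00-fold and shrink the exponent to match, which lifts 39.3% to 44.9%, and that neighbour stores 44.0%.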